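Prinsepiol is a C2-symmetric, cis-fused 3,7-dioxabicyclo[3.3.0]octane: each ring oxygen ties a benzylic carbon (C7, C7') to the OCH2 carbon of the other half (C9', C9), and each neighbouring carbon (C8, C8') carries a tertiary hydroxyl. This O–C7/HO–C8 pair is the footprint of a C7–C8 epoxide opened at C7 by the C9' hydroxyl. The route therefore rests on one operation in which a Lewis acid lets a (2S,2'S,3S,3'S)-3,3'-diaryl-2,2'-bis(hydroxymethyl)-2,2'-bioxirane (phenols as pivalates) close ring 1 (C7–O–C9'–C8'–C8) and ring 2 (C7'–O–C9–C8–C8') by two 5-endo epoxide openings with inversion at C7 and C7'. The bis-epoxide comes from vanillin and dimethyl succinate through an (E,E)-diene diol.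

Key step: step 8

Assumption: lignan numbering is used (C7/C7' = ArCH–O, C8/C8' = C–OH, C9/C9' = OCH2), and the titanium–tartrate epoxidation is taken to show the face selectivity established for (E)-2-substituted 3-arylprop-2-en-1-ols.

Step 1
Reactants: 1 vanillin; 2 dimethyl succinate
Product: 3 (E)-4-(4-hydroxy-3-methoxyphenyl)-3-(methoxycarbonyl)but-3-enoic acid
Conditions: 2 (3 equiv), LiOMe (3.5 equiv), MeOH, reflux; then aq. HCl
Reagents that add atoms: none
Why: Stobbe condensation (aldol addition of the succinate enolate, lactonisation, eliminative ring opening) should give the half-ester as the (E)-isomer with the aryl group trans to CO2Me, LiOMe in methanol being the base that tolerates an aldehyde carried as its phenoxide, while methyl esters in methanol exclude ester scrambling.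

Step 2
Reactants: 3
Product: 4 dimethyl (E)-2-(4-hydroxy-3-methoxybenzylidene)succinate
Conditions: MeOH, H2SO4 (cat.), reflux
Reagents that add atoms: methanol, CO
Why: Fischer esterification of the free carboxylic acid restores the second ester needed for another condensation, and neither the phenol nor the (E)-alkene is affected.

Step 3
Reactants: 4; 1 vanillin
Product: 5 (2E,3E)-2,3-bis(4-hydroxy-3-methoxybenzylidene)succinic acid monomethyl ester
Conditions: 1 (1.2 equiv), LiOMe (5 equiv), MeOH, reflux, subdued light; then aq. HCl
Reagents that add atoms: none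
Why: A second Stobbe condensation at the remaining CH2 of 4 follows the same addition, lactonisation and ring-opening course and should again place the new aryl group trans to its own carboxyl, so that in the (E,E)-diene each aryl group is cis to the other half.

Step 4
Reactants: 5
Product: 6 dimethyl (2E,3E)-2,3-bis(4-hydroxy-3-methoxybenzylidene)succinate
Conditions: MeOH, H2SO4 (cat.), reflux, subdued light
Reagents that add atoms: methanol, CO
Why: Fischer esterification converts the conjugated acid into the methyl ester without etherifying the two phenols, which a base and an alkyl halide would not spare.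

Step 5
Reactants: 6
Product: 7 (2E,3E)-2,3-bis(4-hydroxy-3-methoxybenzylidene)butane-1,4-diol
Conditions: iBu2AlH (10 equiv), THF/CH2Cl2, −78 → 0 °C; aq. KNaC4H4O6 (potassium sodium tartrate)
Reagents that add atoms: none
Why: Aluminium hydride 1,2-reduction of both conjugated esters to primary allylic alcohols, with the excess reagent covering the two phenols as aluminium phenoxides, leaves the trisubstituted alkenes and their (E)-geometry untouched, and the neutral tartrate work-up avoids acid on the electron-rich diene.

Step 6
Reactants: 7; 8 pivaloyl chloride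
Product: 9 (2E,3E)-2,3-bis(3-methoxy-4-pivaloyloxybenzylidene)butane-1,4-diol
Conditions: 8 (2.1 equiv), 1 M aq. NaOH (2.2 equiv), Bu4NHSO4 (5 mol %), CH2Cl2, 0 °C
Reagents that add atoms: pivaloyl chloride, CC(C)(C)C(Cl)=O
Why: Schotten–Baumann acylation under phase transfer ionises only the phenols, and the phenoxides take up the hindered acyl chloride much faster than the neutral primary allylic alcohols, so both CH2OH groups stay free for steps 7 and 8.

Step 7
Reactants: 9
Product: 11 (2S,2'S,3S,3'S)-2,2'-bis(hydroxymethyl)-3,3'-bis(3-methoxy-4-pivaloyloxyphenyl)-2,2'-bioxirane, via mono-epoxide 10 (not isolated)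
Conditions: Ti(OiPr)4 (0.3 equiv), L-(+)-diisopropyl tartrate (0.36 equiv), tBuOOH (4 equiv, in decane), 4 Å MS, CH2Cl2, −25 °C; aq. Na2SO4
Reagents that add atoms: tert-butyl hydroperoxide, CC(C)(C)OO
Why: Sharpless asymmetric epoxidation delivers peroxide oxygen syn-stereospecifically to the face of each titanium-bound allylic alcohol selected by the L-(+)-tartrate, which for an (E)-2-substituted 3-arylprop-2-en-1-ol makes both oxirane carbons S (C7, C8 and C7', C8') with the aryl group still cis to the other half, while a wrong-face event at one alkene is diverted into the separable meso-type diastereomer and so raises the enantiomeric purity of 11.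

Step 8
Reactants: 11
Product: 13 prinsepiol bis(pivalate), (1S,2R,5S,6R)-2,6-bis(3-methoxy-4-pivaloyloxyphenyl)-3,7-dioxabicyclo[3.3.0]octane-1,5-diol, via monocyclic epoxy triol 12 (not isolated)
Conditions: BF3·OEt2 (0.2 equiv), CH2Cl2 (high dilution), −78 → −20 °C; Et3N, then aq. NaHCO3
Reagents that add atoms: none
Why: BF3 binds an oxirane oxygen and loosens the benzylic C7–O bond, and the C9' hydroxyl of the other half attacks C7 from the side opposite the departing oxygen, which stays on C8 as the tertiary hydroxyl; the closest known reaction type is the acid-promoted cyclisation of 4-aryl-3,4-epoxy alcohols to 2-aryl-3-hydroxytetrahydrofurans. Ring 1 (C7–O–C9'–C8'–C8) closes by a 5-endo epoxide opening to give 12, and ring 2 (C7'–O–C9–C8–C8') then closes in the same 5-endo mode, which is possible because C9 and C7' sit on the same face of ring 1 in the (8S,8'S) series. C7 and C7' are set by inversion of the oxirane carbons (S to R) and are thus controlled by the (E)-alkene geometry and the epoxidation face of step 7, while C8 and C8' keep their configuration because their C–O bonds are never broken. Since each aryl group is cis to the other half on its oxirane, inversion places it cis to the neighbouring hydroxyl, that is exo on the cis-fused bicycle, as in the target. The step needs regioselectivity for C7 over C8 and clean inversion: attack at C8, or attack of a hydroxymethyl group on its own oxirane, would give an oxetane, and the pivalate-bearing aryl rings carry enough positive charge to direct opening to C7 yet are too electron-poor to release a free benzylic cation that would scramble C7 or start a 1,2-shift.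

Step 9
Reactants: 13
Product: 14 prinsepiol, (1S,2R,5S,6R)-2,6-bis(4-hydroxy-3-methoxyphenyl)-3,7-dioxabicyclo[3.3.0]octane-1,5-diol
Conditions: K2CO3 (2.5 equiv), MeOH, 0 °C → rt; aq. NH4Cl
Reagents that add atoms: none
Why: Base-mediated transesterification (methanolysis) removes the two aryl pivalates because phenoxide is a good leaving group, while the benzylic ethers, the tertiary alcohols and all four stereocentres are inert to carbonate in methanol.

Compound list
1 | vanillin (4-hydroxy-3-methoxybenzaldehyde) | COc1cc(C=O)ccc1O | starting material
2 | dimethyl succinate | COC(=O)CCC(=O)OC | starting material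
3 | (E)-4-(4-hydroxy-3-methoxyphenyl)-3-(methoxycarbonyl)but-3-enoic acid (aryl trans to CO2Me) | COC(=O)/C(CC(O)=O)=C/c1ccc(O)c(OC)c1 | intermediate
4 | dimethyl (E)-2-(4-hydroxy-3-methoxybenzylidene)succinate | COC(=O)/C(CC(=O)OC)=C/c1ccc(O)c(OC)c1 | intermediate
5 | (2E,3E)-2,3-bis(4-hydroxy-3-methoxybenzylidene)succinic acid monomethyl ester (each aryl cis to the other half) | COC(=O)/C(=C/c1ccc(O)c(OC)c1)/C(=C\c1ccc(O)c(OC)c1)C(O)=O | intermediate
6 | dimethyl (2E,3E)-2,3-bis(4-hydroxy-3-methoxybenzylidene)succinate | COC(=O)/C(=C/c1ccc(O)c(OC)c1)/C(=C\c1ccc(O)c(OC)c1)C(=O)OC | intermediate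
7 | (2E,3E)-2,3-bis(4-hydroxy-3-methoxybenzylidene)butane-1,4-diol | OC/C(=C/c1ccc(O)c(OC)c1)/C(=C\c1ccc(O)c(OC)c1)CO | intermediate
8 | pivaloyl chloride | CC(C)(C)C(Cl)=O | starting material
9 | (2E,3E)-2,3-bis(3-methoxy-4-pivaloyloxybenzylidene)butane-1,4-diol | OC/C(=C/c1ccc(OC(=O)C(C)(C)C)c(OC)c1)/C(=C\c1ccc(OC(=O)C(C)(C)C)c(OC)c1)CO | intermediate
10 | mono-epoxide of 9: (S,S)-oxirane at C7–C8 (aryl trans to CH2OH), second arylidene unit unchanged with its aryl cis to the oxirane carbon | COc1cc([C@@H]2O[C@]2(CO)/C(CO)=C\c3ccc(OC(=O)C(C)(C)C)c(OC)c3)ccc1OC(=O)C(C)(C)C | intermediate (not isolated)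
11 | (2S,2'S,3S,3'S)-2,2'-bis(hydroxymethyl)-3,3'-bis(3-methoxy-4-pivaloyloxyphenyl)-2,2'-bioxirane (7S,7'S,8S,8'S) | COc1cc([C@@H]2O[C@]2(CO)[C@@]3(CO)O[C@H]3c4ccc(OC(=O)C(C)(C)C)c(OC)c4)ccc1OC(=O)C(C)(C)C | intermediate
12 | monocyclic epoxy triol: tetrahydrofuran ring 1 closed (7R,8S; C8 bears OH and CH2OH), C8' spiro to the intact (7'S,8'S)-aryl oxirane | COc1cc([C@H]2OC[C@@]3(O[C@H]3c4ccc(OC(=O)C(C)(C)C)c(OC)c4)[C@]2(O)CO)ccc1OC(=O)C(C)(C)C | intermediate (not isolated)
13 | prinsepiol bis(pivalate) (7R,7'R,8S,8'S) | COc1cc([C@H]2OC[C@]3(O)[C@@H](c4ccc(OC(=O)C(C)(C)C)c(OC)c4)OC[C@]23O)ccc1OC(=O)C(C)(C)C | intermediate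
14 | prinsepiol (7R,7'R,8S,8'S) | COc1cc([C@H]2OC[C@]3(O)[C@@H](c4ccc(O)c(OC)c4)OC[C@]23O)ccc1O | target

Total step count: 9. Longest linear sequence: 9 steps (from 1 and 2 to 14).

Steps most likely to fail

Step 8. The Lewis acid may ionise the benzylic C–O bond before the hydroxyl arrives, with loss of inversion at C7. Other risks are a 1,2-shift to a carbonyl compound, fluoride transfer from boron, intermolecular ether formation, and a halt after ring 1. The fallback replaces acid-promoted displacement by a base-triggered quinone-methide closure. It sets out from 11 and comes back at target 14. NaOMe (2.2 equiv) in THF at 0 °C → rt cleaves both pivalates to the bis-phenol bis-epoxide F1, which is not isolated. Its phenoxides push open the oxiranes by vinylogous elimination, with the C8–O and C8'–O bonds intact, to the bis(quinone methide) tetrol F2 (drawn with both halves opened). Each CH2OH then adds to the exocyclic C7' or C7 of the other half in a 5-exo-trig oxa-Michael addition that restores the arene. C8 and C8' remain as set in step 7. C7 and C7' would then rest on the preference for exo aryl groups on the cis-fused bicycle, which is the course quinone-methide closures to furofuran lignans take.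

Step 7. The 1,4-diol may bind titanium as a chelate, which would slow turnover and erode facial selectivity, and the first aryl oxirane may be opened prematurely by the Lewis-acidic catalyst. The fallback is a reagent-controlled Shi epoxidation without hydroxyl direction or Lewis acid. It sets out from 9 and comes back at 11. It uses the L-fructose-derived enantiomer of the Shi ketone (1,2:4,5-di-O-isopropylidene-L-erythro-hexo-2,3-diulopyranose, from L-sorbose), KHSO5 (as 2KHSO5·KHSO4·K2SO4), K2CO3 buffer, Bu4NHSO4, MeCN/dimethoxymethane/water, 0 °C. The trans-ArCH=C–CH2OH unit belongs to the alkene class for which this dioxirane is face-selective. The catalyst enantiomer is the one expected from the spiro transition-state model to give the (S,S)-oxiranes. The hindered pivalates should tolerate the cold buffer, and this fallback makes no compound outside the list (entry F0).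

Step 3. The condensation may stall because both partners are phenoxides, which lowers the electrophilicity of the aldehyde and the acidity of the CH2 group, so that ester hydrolysis or aldehyde disproportionation takes over. The fallback masks both phenols as allyl ethers, so neutral partners condense. It sets out from 4 and 1 and comes back at 5. Allyl bromide and K2CO3 in acetone give dimethyl (E)-2-(4-allyloxy-3-methoxybenzylidene)succinate F3 from 4 and 4-allyloxy-3-methoxybenzaldehyde F4 from 1. Stobbe condensation of F3 with F4 (NaOMe, MeOH, reflux; aq. HCl) gives (2E,3E)-2,3-bis(4-allyloxy-3-methoxybenzylidene)succinic acid monomethyl ester F5. Allyl transfer to morpholine with Pd(PPh3)4 (cat.) in THF at rt then returns 5.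

Further compounds
F1 | step 8 | (2S,2'S,3S,3'S)-3,3'-bis(4-hydroxy-3-methoxyphenyl)-2,2'-bis(hydroxymethyl)-2,2'-bioxirane | COc1cc([C@@H]2O[C@]2(CO)[C@@]3(CO)O[C@H]3c4ccc(O)c(OC)c4)ccc1O
F2 | step 8 | bis(quinone methide) tetrol: 2,3-bis(hydroxymethyl)butane-2,3-diol carrying a (3-methoxy-4-oxocyclohexa-2,5-dien-1-ylidene)methyl group on C2 and on C3, C8 and C8' as in 11 | COC1=CC(=C[C@@](O)(CO)[C@](O)(CO)C=C2C=CC(=O)C(OC)=C2)C=CC1=O
F0 | step 7 | none | none
F3 | step 3 | dimethyl (E)-2-(4-allyloxy-3-methoxybenzylidene)succinate | COC(=O)/C(CC(=O)OC)=C/c1ccc(OCC=C)c(OC)c1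
F4 | step 3 | 4-allyloxy-3-methoxybenzaldehyde | COc1cc(C=O)ccc1OCC=C
F5 | step 3 | (2E,3E)-2,3-bis(4-allyloxy-3-methoxybenzylidene)succinic acid monomethyl ester | COC(=O)/C(=C/c1ccc(OCC=C)c(OC)c1)/C(=C\c1ccc(OCC=C)c(OC)c1)C(O)=O
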